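We carry one ratio to this flask: the split, product divided by starting material once the readings have gone flat.

| flask | starting material | gas phase | protic impurity | remark | time |
|---|---|---|---|---|---|
| oak | 10 mM | 3.1 mM (held) | 1 mM | run made earlier |  |
| alder | 40 mM | 3.1 mM (held) | 1 mM | run made earlier |  |
| ash | 20 mM | 3.1 mM (held) | 0.50 mM | run made earlier |  |
| flask | 20 mM | 3.1 mM (held) | 1.00 mM |  | 15 min |

| run | time / min | starting material / % | product / % |
|---|---|---|---|
| oak | 1.00 | 76.8 | 14.3 |
| oak | 1.50 | 76.7 | 14.8 |
| oak | 2.50 | 75.9 | 14.5 |
| oak | 4.00 | 76.2 | 14.1 |
| oak | 8.00 | 76.0 | 14.2 |
| oak | 12.0 | 76.8 | 13.2 |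
| alder | 2.00 | 82.5 | 14.0 |
| alder | 4.00 | 83.9 | 14.6 |
| alder | 6.00 | 83.2 | 14.3 |
| alder | 8.00 | 83.7 | 14.3 |
| alder | 10.0 | 82.3 | 14.8 |
| alder | 12.0 | 82.3 | 15.2 |
| ash | 1.00 | 84.0 | 14.7 |
| ash | 2.00 | 83.2 | 15.1 |
| ash | 3.00 | 83.4 | 14.9 |
| ash | 6.00 | 83.1 | 14.7 |
| ash | 12.0 | 83.3 | 13.9 |

(scatter of a reading: 0.5 percentage points)

- at the start none of the gas phase is in solution
- the reaction counts as stopped when no species that holds the starting material changes by six tenths of a point or more over the second half of the time

- at 15 min, what has stopped the reaction, if anything has (forward and back rates have come level / all of the starting material has reacted / it is still moving)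
- share of the starting material used up at 15 min
- product at 15 min, in percent of the starting material charged
- amount of product if the flask were left three thousand times as long, in percent of the starting material charged

Averaging each run's readings gives a small table; "missing" is the charge not found as starting material or product.

| run | charged | protic impurity | missing | product / starting material |
|---|---|---|---|---|
| oak | 10 mM | 1 mM | 0.942 mM | 0.186 |
| alder | 40 mM | 1 mM | 0.993 mM | 0.175 |
| ash | 20 mM | 0.50 mM | 0.388 mM | 0.176 |

The missing column follows the impurity, not the charge, so we read the impurity as the limiting reagent of a loss that takes starting material about one to one. The last column barely shifts from alder to ash, and oak stands 0.0110 higher, although the charge runs from 10 mM to 40 mM. Starting material remains and the columns hold nearly level up to 12.0 min, so we read a balance under held gas. We take the mean of the three runs as the split, the plateau ratio of product to starting material: 0.179.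

For the flask, the charge less the impurity divides in the ratio 0.179. Product is then 14.4% and conversion 19.4%, and we commit to a balance at the asked time and to the same product for the long wait.

The forecast gives forward and back rates have come level, with 19.4% used up, 14.4% product and 14.4% in the long run, holding that “this is an equilibrium with held gas”.

The flask gives forward and back rates have come level, with 19.3% used up, 14.3% product and 14.3% in the long run.

    starting material + protic impurity → quenched substrate (k = 853 M⁻¹ s⁻¹)
    gas phase ⇌ dissolved gas, rate k2*(csat - [dissolved gas]) (kL = 0.149 s⁻¹)
    starting material + dissolved gas ⇌ product (K = 530 M⁻¹, k = 33.2 M⁻¹ s⁻¹)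
    dissolved gas → decomposed reagent (k = 1.23 s⁻¹)

In the flask, the step joining starting material and dissolved gas has a relaxation half-life of 1.14 s, far shorter than the 15 min of the run, and its backward turnover is 98% of the forward one. Dissolved gas stands there at 0.335 mM, less than the saturation level of 3.1 mM, and the equilibrium constant of that step times this dissolved gas, 0.178, matches the flask's ratio of product to starting material, 0.178.

For a neighbour flask with 2.5 mM of protic impurity, the split of 0.179 gives 13.3% product and 25.8% conversion. That neighbour computes to 13.2% and 25.7%.

Readings and results are calculated for substances that don't exist, noise included.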